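Atom numbers Cn are the drimane numbers of one half of the target (ring A: C1–C5 and C10; ring B: C5–C10; C11 on C9; second half primed). β is the face of the C10 methyl. Locants inside systematic names belong to the name.

## Analysis of the target

Compound 27 (C30H50) is a hydrocarbon made of two identical trans-fused decalin halves (rings A and B of a drim-8-ene) joined by the ethano bridge C11–C11′. Each half has two stereocentres, C5 (S) and C10 (S), with the C5 hydrogen and the C10 methyl trans across the ring fusion. The halves are homochiral, so the molecule is C2-symmetric. The synthesis can therefore end by joining two molecules of one enantiopure C15 unit, but any minor enantiomer of that unit ends up in a meso diastereomer, so the enantiomeric purity of the monomer matters. The only functional groups are two tetrasubstituted C8=C9 alkenes. They tolerate base, hydride and radicals, but strong acid can shift them or make them cyclise onto each other across the bridge, so every heteroatom must be removed under neutral or basic conditions. The hard points are the quaternary C10 (between the alkene carbon C9 and C5, one carbon from the quaternary C4), the position of the C8=C9 alkene, and the bond between the two hindered carbons C11 and C11′. The strategy rests on ring A: C1–C5 and C10, with the C4 gem-dimethyl and the C10 methyl, form the pattern of a 3,5,5-trimethylcyclohex-2-enone. Its γ-carbon C5 carries the chain C6–C7 and its β-carbon is C10. C9 must be attached to this crowded β-carbon; a [2+2] photocycloaddition with allene does this, and the strain of the cyclobutane then allows the surplus C1–C8 bond to be cut.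

## Retrosynthetic reasoning

**C11–C11′.** Cutting the central bond of 27 gives two molecules of allylic bromide 26. This is the only bond whose cleavage halves the molecule, and C11 is allylic in both halves. The forward reductive coupling must join the primary termini; the other allylic terminus, C8, is fully substituted.

**C11–Br and the alkene position.** Bromide 26 comes from tertiary allylic alcohol 25 by allylic transposition, which places the alkene at C8=C9 without any acid-mediated isomerisation. Alcohol 25 comes from exocyclic enone 24 by 1,2-addition of a methyl organometallic, which supplies the C8 methyl.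

**C9–C11.** Enone 24 is the dehydration product of hydroxymethyl ketone 22. Its C9–C11 bond is made from formaldehyde 20 and the dianion of β-keto sulfone 19, giving 21, which is then desulfonylated. A plain C8 ketone would enolise towards C7, away from the quaternary C10. The sulfone at C7 takes the first deprotonation and leaves C9 as the only site for the second.

**C7–C8 (ring B).** β-Keto sulfone 19 is opened to ester sulfone 18; forward, the C7 sulfonyl carbanion acylates the C8 ester. An acyloin-type closure of a diester would put oxygen on both C7 and C8 with nothing to distinguish them, and a Dieckmann closure would give a five-membered ring. The sulfone gives a six-membered ring with one defined carbonyl.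

**C2 oxygen.** Ester 18 comes from keto ester 16 by reductive removal of the C2 carbonyl through its tosylhydrazone 17. This oxygen is needed only for the photochemistry and the ring cleavage.

**C1–C8 (reconnection).** Keto ester 16 is the retro-Claisen product of cyclobutane-1,3-dione 15, which comes from methylenecyclobutane 14 by oxidative cleavage of the exocyclic alkene. Forward, ring strain drives the cleavage of C1–C8 and leaves C10–C9H2–C8O2Me.

**C10–C9 and C1–C8 (key step).** Adduct 14 is disconnected into enone 12 and allene 13. The photocycloaddition creates the quaternary C10 next to the C5 methine and the C4 gem-dimethyl carbon, and must place C9 trans to the C5 side chain.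

**Side-chain adjustment.** Enone 12 comes from sulfone 11 by allylic oxidation, and 11 from ester 8 through alcohol 9 and mesylate 10. The ester is converted to the sulfone while it is the only carbonyl group, because after the ring cleavage a second ester could not be told apart from the C8 ester. C7 is therefore carried through the photochemical step as CH2SO2Ph, a spectator there. A route to 12 by enolate alkylation of a cyclic vinylogous ester, organolithium addition and transposition was set aside. No dependable enantioselective alkylation exists beside a quaternary carbon, and an ester in the electrophile would not survive the organolithium.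

**C5–C6.** Ester 8 is disconnected by a Johnson–Claisen rearrangement into allylic alcohol 5 and trimethyl orthoacetate 6 (through ketene acetal 7). The C–O stereocentre of 5 is transferred to C5.

**Ring A.** Alcohol 5 comes from enone 4 by enantioselective reduction, and 4 from isobutyraldehyde 1 and ethyl vinyl ketone 2 by annulation through keto aldehyde 3.

## Alternatives that were turned down

**Alternative 1:** The C5–C10 bond is disconnected by a semipinacol ring expansion.
- **Forward key step:** a boron Lewis acid ionises a trisubstituted epoxide at C10 of an epoxy cyclopentenol. The alkenyl carbon C5 shifts from the carbinol carbon C9 to C10, anti to the leaving oxygen. This gives cyclohexenone A1 with the C9 ketone, the quaternary C10 and a C1 carbinol.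
- **For:** the shift is stereospecific, so C10 follows the epoxide configuration. The C9 carbonyl is where C11 must be attached, with C8 alpha to it for methylation. On ring B functionality this is stronger than the chosen route, which needs a sulfone to steer reaction to C9.
- **Against:** A1 holds only ring B. Ring A must still be closed from the vinyl group on C4, and the C1 and C2 oxygens removed. C5 is sp2 in A1, so the trans ring fusion would depend on a late reduction of an alkene between two quaternary carbons, with no element to enforce the face. The C9 ketone is flanked by C10 and, after methylation, a substituted C8, so attaching C11 and dehydrating towards C8 would be difficult.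
- **Comparison:** the step count would not be lower. The chosen route fixes the C5/C10 relationship when C10 is made and keeps ring A intact from a simple enone. In place of the ready C9 carbonyl it offers three sulfone-directed steps.

**Alternative 2:** Both bicyclic halves are disconnected at once (C4–C5 and C9–C10 in each), with C11–C11′ already in an open C30 chain.
- **Forward key step:** an alkylaluminium Lewis acid opens two terminal (S)-epoxides. Each cation is captured by a trisubstituted alkene (ring A) and then by an allylsilane (ring B), which ends the cascade as an exocyclic C8 methylene. The product is α-onocerin A2.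
- **For:** the whole skeleton and all ring-fusion centres form in one step, and no dimerisation is needed. On step economy for the skeleton and on the C11–C11′ bond this is clearly stronger than the chosen route.
- **Against:** the epoxides that start the cascade and carry the chirality leave two 3β-hydroxyls that the target lacks, so two deoxygenations follow. The alkenes of A2 are exocyclic. Moving them to C8=C9 needs acid on a molecule whose two alkenes can reach each other across the bridge, with the trisubstituted ring isomer as a further competitor. Two independent bicyclisations also multiply any imperfect selectivity.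
- **Comparison:** the chosen route is longer. It removes its one extra oxygen (C2) on a monomer and places each alkene by allylic transposition before the halves are joined, so the dimer never sees acid.

**Alternative 3:** C8 with its methyl is inserted between C9 and C7 by ring expansion.
- **Forward key step:** Lewis-acid-promoted addition of diazoethane A5 to the saturated ketone of the Hajos–Parrish ketone A4, then 1,2-shift of C7 with loss of nitrogen. This gives A3, the 8-methyl homologue of the Wieland–Miescher ketone.
- **For:** A4 is available enantiopure in one organocatalytic step. A3 has the C9 ketone and C8 methyl in place and an enone in ring A for the classical installation of the C4 gem-dimethyl group with a trans ring fusion. That sequence is better precedented than the photochemical step, and ring B is again better functionalised than in the chosen route.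
- **Against:** the reacting ketone is next to the quaternary C10, so diazoalkane addition is slow. Migration of the quaternary carbon, epoxide formation and reaction at the enone carbonyl compete. A5 is hazardous and must be made fresh. Afterwards the C3 oxygen must be removed, the C4 gem-dimethyl group added, and C11 attached to a doubly hindered C9 ketone with dehydration directed towards C8.
- **Comparison:** the step count is similar. The chosen route builds C10 with its C4 and C5 neighbours already present and avoids the dehydration regiochemistry.

Key step: step 7

## Route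

**Step 1**
Reactants: 1 isobutyraldehyde; 2 ethyl vinyl ketone
Product: 4 2,4,4-trimethylcyclohex-2-en-1-one, via keto aldehyde 3 (not isolated)
Conditions: H2SO4 (cat.), toluene, 45 °C then reflux (Dean–Stark)
Reagents that add atoms: none
Why: Acid-catalysed Robinson annulation: the enol of 1 adds to 2 (Michael addition), and keto aldehyde 3 closes by aldol condensation of the ethyl ketone α-carbon onto the non-enolisable aldehyde. No stereocentre is formed.

**Step 2**
Reactants: 4 2,4,4-trimethylcyclohex-2-en-1-one
Product: 5 (R)-2,4,4-trimethylcyclohex-2-en-1-ol
Conditions: (S)-Me-CBS oxazaborolidine (10 mol %), BH3·SMe2, THF, −20 °C; MeOH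
Reagents that add atoms: none
Why: Corey–Bakshi–Shibata reduction: the ketone binds to the catalyst with the α-methylated alkenyl arm as the large group, and hydride is delivered within the complex to one face, which should give the (R)-alcohol by 1,2-reduction only.

**Step 3**
Reactants: 5 (R)-2,4,4-trimethylcyclohex-2-en-1-ol; 6 trimethyl orthoacetate
Product: 8 methyl 2-[(1S)-2,6,6-trimethylcyclohex-2-en-1-yl]acetate, via ketene acetal 7 (not isolated)
Conditions: 6 (5 equiv), EtCO2H (cat.), xylene, 140 °C, MeOH distilled off
Reagents that add atoms: none
Why: Johnson–Claisen rearrangement: acid-catalysed exchange gives ketene acetal 7, and its [3,3] shift forms C5–C6 on the ring face that carried the C–O bond, so the (R) carbinol centre becomes the (S) centre at C5. Formation of the ester carbonyl drives the new bond even beside the gem-dimethyl carbon.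

**Step 4**
Reactants: 8 methyl 2-[(1S)-2,6,6-trimethylcyclohex-2-en-1-yl]acetate
Product: 9 2-[(1S)-2,6,6-trimethylcyclohex-2-en-1-yl]ethan-1-ol
Conditions: LiAlH4, Et2O, 0 °C
Reagents that add atoms: none
Why: Ester reduction by LiAlH4, done while the ester is the only carbonyl group so that the later C8 ester is unique. The alkene and C5 are untouched.

**Step 5**
Reactants: 9 2-[(1S)-2,6,6-trimethylcyclohex-2-en-1-yl]ethan-1-ol
Product: 11 {2-[(1S)-2,6,6-trimethylcyclohex-2-en-1-yl]ethanesulfonyl}benzene, via mesylate 10 (not isolated)
Conditions: MsCl, Et3N, CH2Cl2, 0 °C; then PhSO2Na, NaI (cat.), DMF, 80 °C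
Reagents that add atoms: sodium benzenesulfinate, [Na+].[O-]S(=O)c1ccccc1
Why: Mesylation, then SN2 displacement at an unhindered primary carbon by the sulfur of the sulfinate ion, gives the sulfone that later stabilises the C7 carbanion.

**Step 6**
Reactants: 11 {2-[(1S)-2,6,6-trimethylcyclohex-2-en-1-yl]ethanesulfonyl}benzene
Product: 12 (4S)-3,5,5-trimethyl-4-[2-(phenylsulfonyl)ethyl]cyclohex-2-en-1-one
Conditions: t-BuOOH, Rh2(cap)4 (1 mol %, cap = caprolactamate), K2CO3, CH2Cl2, rt
Reagents that add atoms: tert-butyl hydroperoxide, CC(C)(C)OO
Why: Allylic oxidation by tert-butylperoxy radicals: hydrogen is abstracted from the only ring CH2 next to the alkene, and the allylic peroxide collapses to the conjugated enone. The tertiary allylic C5–H is shielded by the gem-dimethyl group, and the sulfone is inert.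

**Step 7**
Reactants: 12 (4S)-3,5,5-trimethyl-4-[2-(phenylsulfonyl)ethyl]cyclohex-2-en-1-one; 13 allene
Product: 14 (1R,5S,6R)-4,4,6-trimethyl-8-methylidene-5-[2-(phenylsulfonyl)ethyl]bicyclo[4.2.0]octan-2-one
Conditions: 13 (about 15 equiv), THF, −78 °C, hν (Hg lamp, about 350 nm, Pyrex or uranium-glass filter), stopped before full conversion
Reagents that add atoms: none
Why: Light above 300 nm, which the phenyl sulfone does not absorb, excites the enone; intersystem crossing gives the twisted triplet, which adds to 13 stepwise through a triplet 1,4-biradical. Spin inversion and radical recombination then close the four-membered ring, so C10–C9 and C1–C8 are formed and the cyclobutane can only be cis-fused to ring A. The closest known reaction type is the enone–allene [2+2] photocycloaddition of 3-alkylcyclohex-2-enones, which gives head-to-head 8-methylidenebicyclo[4.2.0]octan-2-ones (allene terminus on the β-carbon, central carbon on the α-carbon). C10 is set when the pyramidalised β-carbon bonds axially to the allene terminus anti to the C5 side chain, which allylic strain with the C10 methyl holds pseudoaxial; C9 then lies trans to C6 and the methyl is β. C1 follows from C10 through the cis ring fusion and is removed in step 8. The step needs head-to-head regiochemistry, expected from the known preference of allene, and anti facial selectivity, which the adjacent C5 stereocentre should secure. Short wavelengths are filtered out because the β,γ-unsaturated ketone product can undergo a 1,3-acyl shift on further excitation.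

**Step 8**
Reactants: 14 (1R,5S,6R)-4,4,6-trimethyl-8-methylidene-5-[2-(phenylsulfonyl)ethyl]bicyclo[4.2.0]octan-2-one
Product: 16 methyl 2-[(1R,2S)-1,3,3-trimethyl-5-oxo-2-[2-(phenylsulfonyl)ethyl]cyclohexyl]acetate, via cyclobutane-1,3-dione 15 (not isolated)
Conditions: O3, CH2Cl2, −78 °C; Me2S; aqueous wash; then NaOMe (0.3 equiv), MeOH, 0 °C
Reagents that add atoms: ozone, [O-][O+]=O; methanol, CO
Why: Ozonolysis cleaves only the 1,1-disubstituted alkene to the cyclobutanone. Methoxide then adds to this strained carbonyl of dione 15, and the retro-Claisen cleaves C1–C8 with relief of ring strain, leaving C10–C9H2–C8O2Me and the C2 ketone. C5 and C10 are not enolisable and stay as set.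

**Step 9**
Reactants: 16 methyl 2-[(1R,2S)-1,3,3-trimethyl-5-oxo-2-[2-(phenylsulfonyl)ethyl]cyclohexyl]acetate
Product: 18 methyl 2-[(1R,2S)-1,3,3-trimethyl-2-[2-(phenylsulfonyl)ethyl]cyclohexyl]acetate, via tosylhydrazone 17 (not isolated)
Conditions: TsNHNH2, EtOH, 78 °C; evaporate; catecholborane, CHCl3, 0 °C to rt; NaOAc·3H2O, 60 °C
Reagents that add atoms: none
Why: Reduction of a tosylhydrazone with catecholborane (Kabalka variant of the Caglioti reduction): hydroboration of C=N, then loss of sulfinate and N2, delivers CH2. The carbon stays sp2 until late, which suits a ketone whose axial positions face two syn-axial methyl groups; ester and sulfone should survive.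

**Step 10**
Reactants: 18 methyl 2-[(1R,2S)-1,3,3-trimethyl-2-[2-(phenylsulfonyl)ethyl]cyclohexyl]acetate
Product: 19 (4aS,8aR)-5,5,8a-trimethyl-3-(phenylsulfonyl)octahydronaphthalen-2(1H)-one (C3 epimers)
Conditions: LDA (2.2 equiv), THF, −78 to 0 °C; aq. NH4Cl
Reagents that add atoms: none
Why: Intramolecular acylation of an α-sulfonyl carbanion by an ester (Dieckmann-type). LDA removes the accessible C7–H next to sulfur in preference to the neopentyl C9–H, and the anion closes ring B on C8 from two equatorial arms, giving the trans-decalin. Deprotonation of the acidic β-keto sulfone product drives the closure.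

**Step 11**
Reactants: 19 (4aS,8aR)-5,5,8a-trimethyl-3-(phenylsulfonyl)octahydronaphthalen-2(1H)-one; 20 formaldehyde
Product: 21 (4aS,8aS)-1-(hydroxymethyl)-5,5,8a-trimethyl-3-(phenylsulfonyl)octahydronaphthalen-2(1H)-one (C1 and C3 epimers)
Conditions: LDA (2.2 equiv), THF, −78 to 0 °C; 20 (1.1 equiv, THF solution from cracked paraformaldehyde), −78 °C; aq. NH4Cl
Reagents that add atoms: none
Why: γ-Functionalisation of a β-keto sulfone dianion: the first equivalent of base gives the sulfonyl-stabilised enolate at C7, and the second removes a C9 proton, the only other α-position. The more basic C9 carbanion adds to formaldehyde; the C7 and C9 configurations do not matter because both centres are later CH2 or sp2.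

**Step 12**
Reactants: 21 (4aS,8aS)-1-(hydroxymethyl)-5,5,8a-trimethyl-3-(phenylsulfonyl)octahydronaphthalen-2(1H)-one
Product: 22 (4aS,8aS)-1-(hydroxymethyl)-5,5,8a-trimethyloctahydronaphthalen-2(1H)-one (C1 epimers)
Conditions: Al(Hg), THF/H2O (9:1), rt
Reagents that add atoms: none
Why: Reductive cleavage of the C–S bond of a β-keto sulfone by aluminium amalgam (electron transfer, loss of sulfinate, protonation of the enolate). The near-neutral medium should avoid retro-aldol loss of the hydroxymethyl group.

**Step 13**
Reactants: 22 (4aS,8aS)-1-(hydroxymethyl)-5,5,8a-trimethyloctahydronaphthalen-2(1H)-one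
Product: 24 (4aS,8aS)-5,5,8a-trimethyl-1-methylideneoctahydronaphthalen-2(1H)-one, via keto mesylate 23 (not isolated)
Conditions: MsCl, Et3N, CH2Cl2, 0 °C; then DBU, rt
Reagents that add atoms: none
Why: Mesylation of the primary alcohol and E1cB elimination through the C9 enolate give the exocyclic enone. The position of the hydroxymethyl group fixes the regiochemistry.

**Step 14**
Reactants: 24 (4aS,8aS)-5,5,8a-trimethyl-1-methylideneoctahydronaphthalen-2(1H)-one
Product: 25 (4aS,8aS)-2,5,5,8a-tetramethyl-1-methylidenedecahydronaphthalen-2-ol (C2 epimers)
Conditions: MeLi, CeCl3, THF, −78 °C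
Reagents that add atoms: methyllithium, [Li]C
Why: 1,2-Addition of the organocerium reagent to the enone carbonyl brings in the C8 methyl; cerium suppresses enolisation towards C7 and conjugate addition. The configuration of the new carbinol centre does not matter because C8 becomes sp2 in step 15.

**Step 15**
Reactants: 25 (4aS,8aS)-2,5,5,8a-tetramethyl-1-methylidenedecahydronaphthalen-2-ol
Product: 26 (4aS,8aS)-4-(bromomethyl)-3,4a,8,8-tetramethyl-1,2,4a,5,6,7,8,8a-octahydronaphthalene (11-bromodrim-8-ene)
Conditions: PBr3, pyridine (cat.), Et2O, −10 °C
Reagents that add atoms: phosphorus tribromide, BrP(Br)Br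
Why: Allylic transposition (SN2′-type bromination): the activated tertiary allylic alcohol ionises and bromide attacks the unhindered exocyclic terminus C11. This moves the double bond to the tetrasubstituted C8=C9 position, the more stable allylic isomer.

**Step 16**
Reactants: 26 11-bromodrim-8-ene (2 molecules)
Product: 27 1,2-bis[(4aS,8aS)-2,5,5,8a-tetramethyl-3,4,4a,5,6,7,8,8a-octahydronaphthalen-1-yl]ethane (CNP0372467.1)
Conditions: Cp2TiCl2 (0.2 equiv), Mn dust (excess), THF, rt
Reagents that add atoms: none
Why: Reductive Wurtz-type homocoupling of an allylic bromide by Cp2TiCl (trivalent titanium, formed and regenerated by Mn): bromine abstraction gives the allyl radical, which is captured as an allyltitanium species and alkylated by a second molecule of 26. Both partners should react at the primary terminus C11 because the other terminus, C8, is fully substituted, so C11–C11′ forms and both alkenes stay in place. No stereocentre is formed and the medium is neutral.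

## Compound list

1 | isobutyraldehyde | CC(C)C=O | starting material
2 | ethyl vinyl ketone (pent-1-en-3-one) | CCC(=O)C=C | starting material
3 | 2,2-dimethyl-5-oxoheptanal | CCC(=O)CCC(C)(C)C=O | intermediate (not isolated)
4 | 2,4,4-trimethylcyclohex-2-en-1-one | CC1=CC(C)(C)CCC1=O | intermediate
5 | (R)-2,4,4-trimethylcyclohex-2-en-1-ol | O[C@@H]1CCC(C)(C)C=C1C | intermediate
6 | trimethyl orthoacetate | CC(OC)(OC)OC | starting material
7 | 1-methoxy-1-{[(1R)-2,4,4-trimethylcyclohex-2-en-1-yl]oxy}ethene | C=C(OC)O[C@@H]1CCC(C)(C)C=C1C | intermediate (not isolated)
8 | methyl 2-[(1S)-2,6,6-trimethylcyclohex-2-en-1-yl]acetate | COC(=O)C[C@@H]1C(C)=CCCC1(C)C | intermediate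
9 | 2-[(1S)-2,6,6-trimethylcyclohex-2-en-1-yl]ethan-1-ol | OCC[C@@H]1C(C)=CCCC1(C)C | intermediate
10 | 2-[(1S)-2,6,6-trimethylcyclohex-2-en-1-yl]ethyl methanesulfonate | CS(=O)(=O)OCC[C@@H]1C(C)=CCCC1(C)C | intermediate (not isolated)
11 | {2-[(1S)-2,6,6-trimethylcyclohex-2-en-1-yl]ethanesulfonyl}benzene | O=S(=O)(CC[C@@H]1C(C)=CCCC1(C)C)c1ccccc1 | intermediate
12 | (4S)-3,5,5-trimethyl-4-[2-(phenylsulfonyl)ethyl]cyclohex-2-en-1-one (key-step precursor) | O=S(=O)(CC[C@@H]1C(C)=CC(=O)CC1(C)C)c1ccccc1 | intermediate
13 | allene (propadiene) | C=C=C | starting material
14 | (1R,5S,6R)-4,4,6-trimethyl-8-methylidene-5-[2-(phenylsulfonyl)ethyl]bicyclo[4.2.0]octan-2-one (head-to-head adduct, cis-fused, C9 trans to the C5 chain) | O=S(=O)(CC[C@H]1C(C)(C)CC(=O)[C@@H]2C(=C)C[C@]12C)c1ccccc1 | intermediate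
15 | 4,4,6-trimethyl-5-[2-(phenylsulfonyl)ethyl]bicyclo[4.2.0]octane-2,8-dione (cis-fused, C5 and C6 as in 14) | O=S(=O)(CC[C@H]1C(C)(C)CC(=O)[C@@H]2C(=O)C[C@]12C)c1ccccc1 | intermediate (not isolated)
16 | methyl 2-[(1R,2S)-1,3,3-trimethyl-5-oxo-2-[2-(phenylsulfonyl)ethyl]cyclohexyl]acetate | COC(=O)C[C@@]1(C)CC(=O)CC(C)(C)[C@@H]1CCS(=O)(=O)c1ccccc1 | intermediate
17 | tosylhydrazone of 16 | COC(=O)C[C@@]1(C)CC(=NNS(=O)(=O)c2ccc(C)cc2)CC(C)(C)[C@@H]1CCS(=O)(=O)c1ccccc1 | intermediate (not isolated)
18 | methyl 2-[(1R,2S)-1,3,3-trimethyl-2-[2-(phenylsulfonyl)ethyl]cyclohexyl]acetate | COC(=O)C[C@@]1(C)CCCC(C)(C)[C@@H]1CCS(=O)(=O)c1ccccc1 | intermediate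
19 | (4aS,8aR)-5,5,8a-trimethyl-3-(phenylsulfonyl)octahydronaphthalen-2(1H)-one (trans-fused, C3 epimers) | O=C1C[C@@]2(C)CCCC(C)(C)[C@@H]2CC1S(=O)(=O)c1ccccc1 | intermediate
20 | formaldehyde (monomer from paraformaldehyde) | C=O | starting material
21 | (4aS,8aS)-1-(hydroxymethyl)-5,5,8a-trimethyl-3-(phenylsulfonyl)octahydronaphthalen-2(1H)-one (C1 and C3 epimers) | O=C1C(CO)[C@@]2(C)CCCC(C)(C)[C@@H]2CC1S(=O)(=O)c1ccccc1 | intermediate
22 | (4aS,8aS)-1-(hydroxymethyl)-5,5,8a-trimethyloctahydronaphthalen-2(1H)-one (C1 epimers) | O=C1CC[C@H]2C(C)(C)CCC[C@]2(C)C1CO | intermediate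
23 | [(4aS,8aS)-5,5,8a-trimethyl-2-oxodecahydronaphthalen-1-yl]methyl methanesulfonate | O=C1CC[C@H]2C(C)(C)CCC[C@]2(C)C1COS(C)(=O)=O | intermediate (not isolated)
24 | (4aS,8aS)-5,5,8a-trimethyl-1-methylideneoctahydronaphthalen-2(1H)-one | C=C1C(=O)CC[C@H]2C(C)(C)CCC[C@]12C | intermediate
25 | (4aS,8aS)-2,5,5,8a-tetramethyl-1-methylidenedecahydronaphthalen-2-ol (C2 epimers) | C=C1C(C)(O)CC[C@H]2C(C)(C)CCC[C@]12C | intermediate
26 | (4aS,8aS)-4-(bromomethyl)-3,4a,8,8-tetramethyl-1,2,4a,5,6,7,8,8a-octahydronaphthalene (11-bromodrim-8-ene) | BrCC1=C(C)CC[C@H]2C(C)(C)CCC[C@]12C | intermediate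
27 | 1,2-bis[(4aS,8aS)-2,5,5,8a-tetramethyl-3,4,4a,5,6,7,8,8a-octahydronaphthalen-1-yl]ethane (CNP0372467.1) | CC1=C(CCC2=C(C)CC[C@H]3C(C)(C)CCC[C@]23C)[C@@]2(C)CCCC(C)(C)[C@@H]2CC1 | target

## Step count and least certain steps

Total step count: 16. Longest linear sequence: 16 steps (1 to 27 in one line; the last step joins two molecules of 26). Any minor enantiomer left after step 2 would be turned into the meso diastereomer in step 16; 27 should therefore be purified by crystallisation.

**Step 7 (key step).**
- **Risk:** poor facial selectivity. Allene must approach the α-face of C10, which carries an axial C4 methyl in a 1,3-relationship, while the β-face is covered by the C5 chain; if the two effects balance, the cis isomer forms as well. Photodeconjugation of 12 by γ-hydrogen abstraction and secondary photolysis of 14 would lower the conversion.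
- **Fallback, from 12 to 16:** Hosomi–Sakurai allylation of 12 (allyltrimethylsilane, TiCl4, CH2Cl2, −78 °C) is a polar conjugate allylation that tolerates a fully substituted β-carbon. It should give (4S)-3-allyl-3,5,5-trimethyl-4-[2-(phenylsulfonyl)ethyl]cyclohexan-1-one F1 by axial attack anti to the C5 chain. Ozonolysis (O3; Me2S) of the terminal alkene gives keto aldehyde F2, Pinnick oxidation (NaClO2, NaH2PO4, 2-methylbut-2-ene) gives keto acid F3, and esterification (MeI, K2CO3, DMF) returns to the route at 16.

**Step 11.**
- **Risk:** incomplete second deprotonation at the neopentyl C9–H, or proton transfer and a second hydroxymethylation at C7 where formaldehyde is in local excess.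
- **Fallback, from 19 to 22:** Al(Hg) gives (4aS,8aR)-5,5,8a-trimethyloctahydronaphthalen-2(1H)-one F4. Kinetic enolisation away from the quaternary centre (LDA, TMSCl, −78 °C) gives silyl enol ether F5, and Saegusa oxidation (Pd(OAc)2, MeCN) gives enone F6, in which C7 is sp2 and C9 is the only α′-position. LDA at −78 °C and then 20 give hydroxymethyl enone F7, and hydrogenation (H2, Pd/C, EtOAc) returns to the route at 22.

**Step 16.**
- **Risk:** coupling through the tertiary terminus, reduction of the bromide to the hydrocarbon, or elimination to a diene, all favoured by the crowding around C11 (tetrasubstituted alkene and quaternary C10).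
- **Fallback, from 26 to 27:** half of 26 is converted to allylic sulfone F8 (PhSO2Na, DMF). Its lithio derivative (n-BuLi, THF, −78 °C) is alkylated by the other half of 26, giving C30 sulfone F9 by SN2 at C11′ with an unambiguous nucleophile. Reductive removal of the sulfonyl group (Li, EtNH2, −78 °C) returns to the route at 27.

**Step 10.**
- **Risk:** deprotonation next to the ester instead of next to sulfur, or slow attack on an ester carbonyl held beside the quaternary C10, leading to recovered material or intermolecular condensation.
- **Fallback, from 18 to 19:** DIBAL-H (CH2Cl2, −78 °C) reduces the ester to aldehyde F10. LDA then generates the sulfonyl carbanion, which adds to the much more electrophilic aldehyde to give β-hydroxy sulfone F11. Dess–Martin periodinane oxidises F11 and returns to the route at 19.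

## Further compounds

F1 | step 7 | (4S)-3-allyl-3,5,5-trimethyl-4-[2-(phenylsulfonyl)ethyl]cyclohexan-1-one (allyl trans to the C5 chain) | C=CC[C@@]1(C)CC(=O)CC(C)(C)[C@@H]1CCS(=O)(=O)c1ccccc1
F2 | step 7 | 2-[1,3,3-trimethyl-5-oxo-2-[2-(phenylsulfonyl)ethyl]cyclohexyl]acetaldehyde (ring configuration as in 16) | O=CC[C@@]1(C)CC(=O)CC(C)(C)[C@@H]1CCS(=O)(=O)c1ccccc1
F3 | step 7 | 2-[(1R,2S)-1,3,3-trimethyl-5-oxo-2-[2-(phenylsulfonyl)ethyl]cyclohexyl]acetic acid | OC(=O)C[C@@]1(C)CC(=O)CC(C)(C)[C@@H]1CCS(=O)(=O)c1ccccc1
F4 | step 11 | (4aS,8aR)-5,5,8a-trimethyloctahydronaphthalen-2(1H)-one (trans-fused) | O=C1CC[C@H]2C(C)(C)CCC[C@]2(C)C1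
F5 | step 11 | trimethylsilyl enol ether of F4 (double bond C7=C8) | C[Si](C)(C)OC1=CC[C@H]2C(C)(C)CCC[C@]2(C)C1
F6 | step 11 | 5,5,8a-trimethyl-4a,5,6,7,8,8a-hexahydronaphthalen-2(1H)-one (trans-fused, enone C6=C7) | O=C1C=C[C@H]2C(C)(C)CCC[C@]2(C)C1
F7 | step 11 | 1-(hydroxymethyl)-5,5,8a-trimethyl-4a,5,6,7,8,8a-hexahydronaphthalen-2(1H)-one (trans-fused, C1 epimers) | O=C1C=C[C@H]2C(C)(C)CCC[C@]2(C)C1CO
F8 | step 16 | 11-(phenylsulfonyl)drim-8-ene | O=S(=O)(CC1=C(C)CC[C@H]2C(C)(C)CCC[C@]12C)c1ccccc1
F9 | step 16 | 11-phenylsulfonyl derivative of 27 (C11 epimers) | O=S(=O)(C(CC1=C(C)CC[C@H]2C(C)(C)CCC[C@]12C)C1=C(C)CC[C@H]2C(C)(C)CCC[C@]12C)c1ccccc1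
F10 | step 10 | 2-[1,3,3-trimethyl-2-[2-(phenylsulfonyl)ethyl]cyclohexyl]acetaldehyde (ring configuration as in 18) | O=CC[C@@]1(C)CCCC(C)(C)[C@@H]1CCS(=O)(=O)c1ccccc1
F11 | step 10 | 5,5,8a-trimethyl-3-(phenylsulfonyl)decahydronaphthalen-2-ol (trans-fused, C2 and C3 epimers) | OC1C[C@@]2(C)CCCC(C)(C)[C@@H]2CC1S(=O)(=O)c1ccccc1
A1 | alternative 1 | 2-[2-(tert-butyldimethylsilyloxy)-1-hydroxyethyl]-2-methyl-3-(2-methylbut-3-en-2-yl)cyclohex-3-en-1-one (ring B with C9 ketone, quaternary C10, C1 carbinol) | C=CC(C)(C)C1=CCCC(=O)[C@@]1(C)[C@H](O)CO[Si](C)(C)C(C)(C)C
A2 | alternative 2 | α-onocerin (3β,3′β-diol with exocyclic C8 and C8′ methylenes) | C(C[C@H]1C(=C)CC[C@H]2C(C)(C)[C@@H](O)CC[C@]12C)[C@H]1C(=C)CC[C@H]2C(C)(C)[C@@H](O)CC[C@]12C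
A3 | alternative 3 | 2,8a-dimethyl-3,4,8,8a-tetrahydronaphthalene-1,6(2H,7H)-dione (8-methyl homologue of the Wieland–Miescher ketone) | C[C@]12CCC(=O)C=C1CC[C@@H](C)C2=O
A4 | alternative 3 | (S)-Hajos–Parrish ketone, (7aS)-7a-methyl-2,3,7,7a-tetrahydro-1H-indene-1,5(6H)-dione | C[C@]12CCC(=O)C=C1CCC2=O
A5 | alternative 3 | diazoethane | CC=[N+]=[N-]
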